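## Structural features

The target is an unbranched C15 chain, numbered here from the alkyne terminus C1 to the ethyl terminus C15, folded by two ether oxygens into an oxolane (O, C10, C11, C12, C13) and an oxirane (O, C6, C7). The oxolane carries the C14–C15 ethyl group on C13, bromine on C12 and, on C10, the side chain C9(Br)–C8H2–oxirane–C5H2–(E)-C3=C4–C1≡C2. There are six stereocentres, (6S,7R,9S,10R,12S,13R). C12 and C13 are contiguous in the ring, C9 and C10 are contiguous across the ring–chain junction, and C7 stands 1,3 to C9 across the C8 methylene. The ring α-carbons C10 and C13 are cis, the C12 bromine is trans to both, and the oxirane is cis. The fragile groups are the oxirane (acid, halide, Lewis acid), the two secondary bromides (E2; the C9 bromide lies next to the ring oxygen), the C5 methylene (acidic once C2 is an aldehyde) and the terminal enyne. The real difficulty is the relative configuration from C6 to C13: cis across the ring oxygen, relay from the ring to C9 and on to the oxirane, and two C–Br bonds made with inversion at oxygen-flanked carbons. The key step exploits the fact that C10 is bonded to the ring oxygen. In an open-chain ether in which that oxygen already joins C13 to C10, the C10–H bond is hydridic and lies 1,5 to C11, so a carbene at C11 next to a C12 carbonyl can insert into it and close the ring.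

## Logic of the disconnections

27 to 26. The C1–C2 bond is cut, leaving the C2 aldehyde of 26. A one-carbon homologation of an aldehyde is a mild late entry to a terminal alkyne and keeps the E geometry already present at C3=C4. The gain is that no alkyne is carried through the halogenation and oxidation steps. The demand is that a strongly basic carbon nucleophile adds to the aldehyde faster than it removes a C5 proton or attacks a bromide.

26 to 25. The C3=C4 double bond is cut by cross-metathesis logic, back to the terminal alkene of 25 and a simple enal partner. The gain is that 25 holds a single, monosubstituted alkene, because C6=C7 is already masked as the oxirane. The demand is E selectivity and a catalyst that tolerates the oxirane and two bromides.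

25 to 24, 23 and 22. The C9–Br bond is cut to the alcohol 24 (inversion), which goes back through ester 23 to the epimeric alcohol 22 (second inversion). The oxirane is best set under the direction of a C9 hydroxyl that is syn to it, but the bromine must finally occupy that same position, so two inversions are needed. The gain is that one oxygen serves first as control element and then as leaving group. The demand is clean SN2 behaviour at C9 without participation by the ring oxygen and without opening of the oxirane.

22 to 21. The C6–O and C7–O bonds are cut, back to the Z alkene of 21. The demand is transfer of facial information from C9 over the C8 methylene, and oxidation of the internal alkene in preference to the terminal one.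

21 to 20, then to 17 and 18 (through 19), then 17 to 15 (through 16). The C9 oxygen is unmasked from 20, and the C6=C7 bond is cut to aldehyde 17 and the four-carbon ylide 19 made from 18. The aldehyde comes from the terminal alkene of 15 by oxidative cleavage through 16. The gain is a commercial four-carbon unit and a short C7 aldehyde. The demand is Z selectivity, and base mild enough for the C12 bromide and the β-alkoxy aldehyde.

15 to 14 and 13. The C12–Br bond is cut to the all-cis alcohol 14 (inversion), which comes from ketone 13 by hydride delivery to the face opposite both ring substituents. The gain is that C12 is set by the shape of the ring alone, and that the ketone is exactly the group the ring-forming step needs. The demand is a bulky hydride and an SN2 bromination at a ring carbon.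

13 to 12. The C10–C11 bond is cut. This opens the oxolane to the acyclic diazoketone 12, in which C11 is the carbene carbon, C12 the ketone, and the ether oxygen already joins C13 to C10. The gain is the loss of the ring, one C–C bond and the C10 stereocentre in one move, leaving an ether of two chiral-pool pieces. The demand is 1,5 insertion into C10–H in preference to other C–H bonds, with cis selectivity relayed from C13.

12 to 10, 9, 5 and 8 (through 11). The C11–C12 bond is cut to acid 10 and a one-carbon diazo reagent. The O–C13 bond is then cut to the primary alcohol 5 and the triflate 8, joined with inversion at C13. The C9 oxygen is carried as a 4-methoxybenzyl ether rather than a silyl ether: a silyl group next to the primary alkoxide needed for this etherification would migrate from the secondary to the primary oxygen, whereas the benzyl-type ether cannot. It is also removed later under neutral oxidative conditions. The demand is SN2 at an α-carbonyl triflate without elimination or acyl transfer.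

5 to 4, 3, 1 and 2; 8 to 7 and 6. Alcohol 5 goes back through the arylidene acetal 4 to diol 3, whose C7–C8 bond is cut to epoxide 1 and the vinyl nucleophile 2. Triflate 8 goes back through ester 7 to hydroxy acid 6. Both stereocentres (C9 and C13) are bought. The demands are regioselective opening of the epoxide, regioselective reductive opening of the acetal, and no racemisation of the triflate.

## Other disconnections considered

Alternative 1: The cut runs through the two C–O bonds of the oxirane, back to a Z C6=C7 alkene with a free C9 hydroxyl. In the forward sense VO(acac)2 and tert-butyl hydroperoxide would deliver oxygen inside the vanadate ester of that hydroxyl to give the epoxy alcohol A1, leaving the monosubstituted C3=C4 alkene alone.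
- In its favour: it uses a resident stereocentre, it differentiates the two alkenes by proximity, and the chair model for Z-homoallylic alcohols predicts the syn product required.
- Against it as the centre of a plan: it forms no carbon–carbon bond and says nothing about the oxolane. It also fixes C9 as an oxygen whose configuration is the one the bromine must later have, which costs two inversions.
- Comparison: on stereochemical predictability and mildness it is the equal of the carbenoid insertion, arguably the better. It sets two stereocentres against one, but no skeletal bond against one bond and a ring. On step economy there is no difference, because the chosen plan uses this same transformation as step 15 (A1 is the same structure as 22). The two ideas are complementary, and the ring problem was judged the one that should define the route.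

Alternative 2: The cut is at C6–Br with re-formation of the C4–C6 bond. It leads back to the cyclopropyl carbinol A2, in which C4, C5 and C6 form a three-membered ring and C3 is a silylalkynyl carbinol. In the forward sense ZnBr2 and Me3SiBr would ionise the carbinol, and bromide would attack C6 from the side opposite the breaking C4–C6 bond, giving the E-enyne bromide A3. Fluoride or mild base would then remove both silyl groups and close the oxirane by displacement of the C6 bromide.
- In its favour: one step would create the E-enyne and the C6 leaving group with defined configuration, and the oxirane would close stereospecifically without a directing hydroxyl. The endgame needs no strongly basic alkynylation in the presence of the oxirane, and C9 could be brominated with a single inversion.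
- Against it: A2 needs an enantiopure cyclopropane built next to three existing stereocentres. The ionisation is cationic, so it needs a tight, concerted opening to keep inversion at C6. Attack at the C5 methylene (cleaving C4–C5) is a plausible competitor because the C7 oxygen withdraws electron density from C6. The Lewis acid and bromide would also act on a substrate that already holds two secondary bromides and a silyl ether.
- Comparison: the endgame is shorter and gentler, and on that point this alternative is the better. The chosen plan is the safer at its strategic step, which runs early and on simple material. Overall step counts should be similar, because the cyclopropane must be made. The alternative also leaves the oxolane unsolved, so it could be combined with the chosen key step rather than replace it.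

Alternative 3: The cuts are C10–C11 and C12–C13, back to furan A4 and 2-bromoacrolein A5. In the forward sense an amino-acid-derived chiral oxazaborolidinone Lewis acid would catalyse the Diels–Alder reaction to give the oxanorbornene A6, whose bridgeheads are the future C10 and C13 and are cis by geometry.
- In its favour: two skeletal bonds and the ring come from achiral bulk chemicals in one catalytic asymmetric step. The cis relation is a geometric certainty rather than a transition-state preference.
- Against it here: A6 contains neither side chain. The ring alkene must be cleaved into two one-carbon arms that then have to be told apart and homologated separately. The bromo aldehyde centre must be degraded to a C12 ketone before the bromide can be installed as in the chosen plan. The C9 stereocentre would have to be made by addition to an aldehyde next to the ring. Furan is also a reluctant, reversible diene.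
- Comparison: it is better on bonds formed per step, on the certainty of the cis relation and on the cost of starting materials. It is equal in needing the same ketone-to-bromide sequence at C12. It is clearly worse in the number of steps after the key step, whereas the chosen precursor already contains the ethyl group, the C9 oxygen and the three-carbon handle for the side chain.

Key step: step 9

Assumption: the vanadate of 21 in step 15 is taken to react through the usual chair with the oxolanyl group on C9 equatorial, which is the syn preference generally shown by Z-homoallylic alcohols.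

## Route

Step 1
Reactants: 1 (R)-glycidol; 2 vinylmagnesium bromide
Product: 3 (S)-pent-4-ene-1,2-diol
Conditions: 2 (2.5 equiv), CuI (10 mol%), THF, −40 → 0 °C; aq NH4Cl
Reagents that add atoms: none
Why: Copper-catalysed SN2 opening of the epoxide at its unsubstituted carbon by the vinyl Grignard reagent; the stereocentre is not touched (the descriptor changes only through priorities), and alkoxide migration of the Payne type would be degenerate for this epoxide.

Step 2
Reactants: 3 (S)-pent-4-ene-1,2-diol
Product: 4 (4S)-2-(4-methoxyphenyl)-4-(prop-2-en-1-yl)-1,3-dioxolane (both epimers at the acetal carbon)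
Conditions: 4-MeOC6H4CH(OMe)2, PPTS (cat.), CH2Cl2, rt
Reagents that add atoms: 4-methoxybenzaldehyde dimethyl acetal, COC(OC)c1ccc(OC)cc1
Why: Acid-catalysed transacetalisation of a 1,2-diol to the five-membered arylidene acetal; the acetal carbon is lost as a stereocentre in the next step, so its epimers do not matter.

Step 3
Reactants: 4 (4S)-2-(4-methoxyphenyl)-4-(prop-2-en-1-yl)-1,3-dioxolane
Product: 5 (2S)-2-[(4-methoxyphenyl)methoxy]pent-4-en-1-ol
Conditions: i-Bu2AlH, CH2Cl2, −78 → 0 °C; aq KNaC4H4O6
Reagents that add atoms: none
Why: Regioselective reductive opening of the arylidene acetal: the aluminium hydride should coordinate the less hindered primary oxygen and cleave that C–O bond, leaving the 4-methoxybenzyl group on the secondary oxygen, where it cannot migrate under the alkoxide conditions of step 6.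

Step 4
Reactants: 6 (S)-2-hydroxybutanoic acid
Product: 7 methyl (S)-2-hydroxybutanoate
Conditions: MeOH, H2SO4 (cat.), reflux
Reagents that add atoms: methanol, CO
Why: Fischer esterification in excess methanol; no bond to the stereocentre is broken.

Step 5
Reactants: 7 methyl (S)-2-hydroxybutanoate
Product: 8 methyl (2S)-2-[(trifluoromethanesulfonyl)oxy]butanoate
Conditions: Tf2O, 2,6-lutidine, CH2Cl2, −78 → 0 °C
Reagents that add atoms: trifluoromethanesulfonic anhydride, O=S(=O)(OS(=O)(=O)C(F)(F)F)C(F)(F)F
Why: O-Sulfonylation of the secondary alcohol with a hindered base, with retention because only the O–H bond reacts; the triflate is used at once to avoid loss of configuration.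

Step 6
Reactants: 5 (2S)-2-[(4-methoxyphenyl)methoxy]pent-4-en-1-ol; 8 methyl (2S)-2-[(trifluoromethanesulfonyl)oxy]butanoate
Product: 9 methyl (2R)-2-{[(2S)-2-[(4-methoxyphenyl)methoxy]pent-4-en-1-yl]oxy}butanoate
Conditions: NaH, THF, 0 °C; then 8, −40 → 0 °C
Reagents that add atoms: none
Why: Williamson etherification by SN2 displacement of the α-carbonyl triflate by the primary sodium alkoxide, which should invert C13 from S to R; the adjacent carbonyl accelerates substitution and the low temperature holds back E2 and acyl transfer.

Step 7
Reactants: 9 methyl (2R)-2-{[(2S)-2-[(4-methoxyphenyl)methoxy]pent-4-en-1-yl]oxy}butanoate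
Product: 10 (2R)-2-{[(2S)-2-[(4-methoxyphenyl)methoxy]pent-4-en-1-yl]oxy}butanoic acid
Conditions: LiOH, THF/H2O (3:1), 0 °C; then 1 M HCl to pH 3
Reagents that add atoms: lithium hydroxide, [Li+].[OH-]
Why: Saponification at the acyl carbon under conditions cold and mild enough to leave the α-alkoxy stereocentre intact.

Step 8
Reactants: 10 (2R)-2-{[(2S)-2-[(4-methoxyphenyl)methoxy]pent-4-en-1-yl]oxy}butanoic acid
Product: 12 (3R)-1-diazo-3-{[(2S)-2-[(4-methoxyphenyl)methoxy]pent-4-en-1-yl]oxy}pentan-2-one, via mixed carbonic anhydride 11 (not isolated)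
Conditions: ClCO2Et, Et3N, THF, −15 °C; then Me3SiCHN2, MeCN, 0 °C → rt
Reagents that add atoms: ethyl chloroformate, CCOC(Cl)=O (its atoms stay in 11 only); (trimethylsilyl)diazomethane, C[Si](C)(C)C=[N+]=[N-]
Why: Arndt–Eistert-type C-acylation of the diazo carbon by the mixed anhydride, the silyl group leaving with the carbonate; the mixed anhydride is chosen over an acid chloride, which the benzyl-type ether oxygen five atoms away could capture, and the silyl reagent replaces explosive diazomethane.

Step 9
Reactants: 12 (3R)-1-diazo-3-{[(2S)-2-[(4-methoxyphenyl)methoxy]pent-4-en-1-yl]oxy}pentan-2-one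
Product: 13 (2R,5R)-2-ethyl-5-[(1S)-1-[(4-methoxyphenyl)methoxy]but-3-en-1-yl]oxolan-3-one
Conditions: Rh2(OAc)4 (2 mol%), CH2Cl2, rt, slow addition of 12 at high dilution
Reagents that add atoms: none
Why: Rh2(OAc)4 should expel N2 from the diazoketone to give an electrophilic rhodium carbenoid at C11, which inserts into the C10–H bond in a concerted, asynchronous three-centre process with hydride character; the closest known reaction type is the dirhodium-catalysed C–H insertion of α-diazo β-alkoxy ketones to 2,5-cis oxolan-3-ones. The oxolane closes by a 1,5 C–H insertion that forms C10–C11 through a chair-like array of Rh, C11, C12, C13, O and C10. The new C10 stereocentre is controlled by C13: with the ethyl group and the C10 side chain both pseudo-equatorial in that array the ring should close cis, and since insertion proceeds with retention only the choice between the two diastereotopic C10 hydrogens matters. Site selectivity is needed against the C9–H bond, which is also next to an oxygen but would need a 1,6 insertion into a more hindered methine, against the unactivated C15–H bonds and against the remote benzylic C–H bonds; the five-membered ring preference and the activation of C10–H by the ether oxygen should secure it. The C9 oxygen withdraws electron density from C10–H and should slow the insertion without redirecting it, which is why slow addition at high dilution is used against carbene dimerisation. The alkene is too far away for cyclopropanation, the ether oxygen could only form an oxonium ylide through a four-membered ring, and C13 is not involved, so its configuration should be kept.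

Step 10
Reactants: 13 (2R,5R)-2-ethyl-5-[(1S)-1-[(4-methoxyphenyl)methoxy]but-3-en-1-yl]oxolan-3-one
Product: 14 (2R,3R,5R)-2-ethyl-5-[(1S)-1-[(4-methoxyphenyl)methoxy]but-3-en-1-yl]oxolan-3-ol
Conditions: LiBH(s-Bu)3, THF, −78 °C; then H2O
Reagents that add atoms: none
Why: Diastereoselective ketone reduction: the bulky hydride should attack the face opposite the C13 ethyl group and the C10 side chain, placing the C12 hydroxyl cis to both (12R).

Step 11
Reactants: 14 (2R,3R,5R)-2-ethyl-5-[(1S)-1-[(4-methoxyphenyl)methoxy]but-3-en-1-yl]oxolan-3-ol
Product: 15 (2R,3S,5R)-3-bromo-2-ethyl-5-[(1S)-1-[(4-methoxyphenyl)methoxy]but-3-en-1-yl]oxolane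
Conditions: CBr4, P(n-Oct)3, toluene, 70 °C
Reagents that add atoms: carbon tetrabromide, BrC(Br)(Br)Br
Why: Appel reaction: bromide displaces the alkoxyphosphonium group by SN2 from the open face opposite both ring substituents, inverting C12 to S with bromine trans to the ethyl group; the all-cis arrangement keeps the C9 oxygen away from the back side of C12, so participation is not expected.

Step 12
Reactants: 15 (2R,3S,5R)-3-bromo-2-ethyl-5-[(1S)-1-[(4-methoxyphenyl)methoxy]but-3-en-1-yl]oxolane
Product: 17 (3S)-3-[(2R,4S,5R)-4-bromo-5-ethyloxolan-2-yl]-3-[(4-methoxyphenyl)methoxy]propanal, via vicinal diol 16 (not isolated)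
Conditions: OsO4 (2 mol%), NaIO4, 2,6-lutidine, dioxane/H2O (3:1), rt
Reagents that add atoms: osmium tetroxide, O=[Os](=O)(=O)=O (catalytic oxygen carrier); sodium periodate, [Na+].[O-]I(=O)(=O)=O
Why: Lemieux–Johnson cleavage (dihydroxylation, then periodate glycol cleavage) of the only alkene; it is preferred to ozone because of the electron-rich aryl ether, and the buffered medium should spare the β-alkoxy aldehyde, which is used crude.

Step 13
Reactants: 17 (3S)-3-[(2R,4S,5R)-4-bromo-5-ethyloxolan-2-yl]-3-[(4-methoxyphenyl)methoxy]propanal; 18 (but-3-en-1-yl)triphenylphosphonium bromide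
Product: 20 (2R,3S,5R)-3-bromo-2-ethyl-5-[(1S,3Z)-1-[(4-methoxyphenyl)methoxy]hepta-3,6-dien-1-yl]oxolane, via phosphorus ylide 19 (not isolated)
Conditions: 18, NaN(SiMe3)2, THF, −78 °C; then 17, −78 → 0 °C
Reagents that add atoms: none
Why: Wittig olefination with a non-stabilised ylide under lithium-free conditions, which should give the Z alkene through the kinetically favoured cis oxaphosphetane; the low temperature and a slight deficit of base protect the C12 bromide and the β-alkoxy aldehyde from elimination.

Step 14
Reactants: 20 (2R,3S,5R)-3-bromo-2-ethyl-5-[(1S,3Z)-1-[(4-methoxyphenyl)methoxy]hepta-3,6-dien-1-yl]oxolane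
Product: 21 (1S,3Z)-1-[(2R,4S,5R)-4-bromo-5-ethyloxolan-2-yl]hepta-3,6-dien-1-ol
Conditions: DDQ, CH2Cl2/pH 7 buffer (10:1), 0 °C
Reagents that add atoms: none
Why: Oxidative removal of the 4-methoxybenzyl ether by benzylic hydride abstraction and hydrolysis of the hemiacetal; the conditions are neutral and fluoride-free, so the bromide and the skipped diene should survive, and the C9–O bond is not broken.

Step 15
Reactants: 21 (1S,3Z)-1-[(2R,4S,5R)-4-bromo-5-ethyloxolan-2-yl]hepta-3,6-dien-1-ol
Product: 22 (1S)-1-[(2R,4S,5R)-4-bromo-5-ethyloxolan-2-yl]-2-[(2R,3S)-3-(prop-2-en-1-yl)oxiran-2-yl]ethan-1-ol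
Conditions: VO(acac)2 (5 mol%), t-BuOOH, CH2Cl2, 0 °C → rt
Reagents that add atoms: tert-butyl hydroperoxide, CC(C)(C)OO
Why: Hydroxyl-directed epoxidation of a Z-homoallylic alcohol: oxygen is delivered inside the vanadate ester through a chair in which the oxolanyl group on C9 is equatorial and the Z substituent fixes the allylic conformation, so C7 and C6 should be set syn to the C9 hydroxyl (6S,7R) with retention of the cis geometry. The remote terminal alkene is not reached by the directing group.

Step 16
Reactants: 22 (1S)-1-[(2R,4S,5R)-4-bromo-5-ethyloxolan-2-yl]-2-[(2R,3S)-3-(prop-2-en-1-yl)oxiran-2-yl]ethan-1-ol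
Product: 23 (1R)-1-[(2R,4S,5R)-4-bromo-5-ethyloxolan-2-yl]-2-[(2R,3S)-3-(prop-2-en-1-yl)oxiran-2-yl]ethyl 4-nitrobenzoate
Conditions: 4-O2NC6H4CO2H, PPh3, DIAD, THF, 0 °C → rt
Reagents that add atoms: 4-nitrobenzoic acid, OC(=O)c1ccc(cc1)[N+](=O)[O-]
Why: Mitsunobu esterification: the carboxylate displaces the oxyphosphonium group by SN2 and inverts C9 to R; the acidic nucleophile is the usual choice for a hindered secondary carbinol next to a cyclic ether.

Step 17
Reactants: 23 (1R)-1-[(2R,4S,5R)-4-bromo-5-ethyloxolan-2-yl]-2-[(2R,3S)-3-(prop-2-en-1-yl)oxiran-2-yl]ethyl 4-nitrobenzoate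
Product: 24 (1R)-1-[(2R,4S,5R)-4-bromo-5-ethyloxolan-2-yl]-2-[(2R,3S)-3-(prop-2-en-1-yl)oxiran-2-yl]ethan-1-ol
Conditions: K2CO3, MeOH, 0 °C
Reagents that add atoms: none
Why: Methanolysis of the activated aryl ester at the acyl carbon, so C9 keeps its new configuration; the conditions are too mild for opening of the oxirane or loss of HBr.

Step 18
Reactants: 24 (1R)-1-[(2R,4S,5R)-4-bromo-5-ethyloxolan-2-yl]-2-[(2R,3S)-3-(prop-2-en-1-yl)oxiran-2-yl]ethan-1-ol
Product: 25 (2R,3S,5R)-3-bromo-5-[(1S)-1-bromo-2-[(2R,3S)-3-(prop-2-en-1-yl)oxiran-2-yl]ethyl]-2-ethyloxolane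
Conditions: CBr4, P(n-Oct)3, 2,6-di-tert-butylpyridine, toluene, rt → 50 °C
Reagents that add atoms: carbon tetrabromide, BrC(Br)(Br)Br
Why: Appel reaction with SN2 inversion at C9 (R to S), which together with step 16 puts bromine where the directing hydroxyl stood; the non-polar solvent favours direct displacement over ionisation, and the hindered base guards the oxirane against adventitious acid.

Step 19
Reactants: 25 (2R,3S,5R)-3-bromo-5-[(1S)-1-bromo-2-[(2R,3S)-3-(prop-2-en-1-yl)oxiran-2-yl]ethyl]-2-ethyloxolane
Product: 26 (2E)-4-[(2S,3R)-3-{(2S)-2-bromo-2-[(2R,4S,5R)-4-bromo-5-ethyloxolan-2-yl]ethyl}oxiran-2-yl]but-2-enal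
Conditions: crotonaldehyde (10 equiv), second-generation Grubbs catalyst (H2IMes)(PCy3)Cl2Ru=CHPh (5 mol%), CH2Cl2, 40 °C
Reagents that add atoms: (E)-but-2-enal (crotonaldehyde), C/C=C/C=O
Why: Olefin cross-metathesis between a terminal alkene and an electron-poor enal partner, which should give the conjugated enal under thermodynamic control as the E isomer; the substrate holds no other alkene.

Step 20
Reactants: 26 (2E)-4-[(2S,3R)-3-{(2S)-2-bromo-2-[(2R,4S,5R)-4-bromo-5-ethyloxolan-2-yl]ethyl}oxiran-2-yl]but-2-enal
Product: 27 (2R,3S,5R)-3-bromo-5-[(1S)-1-bromo-2-[(2R,3S)-3-[(2E)-pent-2-en-4-yn-1-yl]oxiran-2-yl]ethyl]-2-ethyloxolane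
Conditions: Me3SiCHN2, LiN(i-Pr)2, THF, −78 °C; then 26, −78 → 0 °C
Reagents that add atoms: (trimethylsilyl)diazomethane, C[Si](C)(C)C=[N+]=[N-]
Why: Colvin rearrangement: the lithiated silyl diazomethane adds to the aldehyde, Peterson-type loss of silanolate and then of N2 gives an alkylidene carbene, and a 1,2-shift gives the terminal alkyne, with the reagent carbon becoming C1; the E alkene is not touched, and addition at −78 °C should outrun deprotonation.

## Compound list

1 | (R)-glycidol | OC[C@@H]1CO1 | starting material
2 | vinylmagnesium bromide | C=C[Mg]Br | starting material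
3 | (S)-pent-4-ene-1,2-diol | OC[C@@H](O)CC=C | intermediate
4 | (4S)-2-(4-methoxyphenyl)-4-(prop-2-en-1-yl)-1,3-dioxolane (both acetal epimers) | O1C[C@@H](OC1c2ccc(OC)cc2)CC=C | intermediate
5 | (2S)-2-[(4-methoxyphenyl)methoxy]pent-4-en-1-ol | OC[C@@H](OCc1ccc(OC)cc1)CC=C | intermediate
6 | (S)-2-hydroxybutanoic acid | CC[C@H](O)C(=O)O | starting material
7 | methyl (S)-2-hydroxybutanoate | CC[C@H](O)C(=O)OC | intermediate
8 | methyl (2S)-2-[(trifluoromethanesulfonyl)oxy]butanoate | CC[C@H](OS(=O)(=O)C(F)(F)F)C(=O)OC | intermediate
9 | methyl (2R)-2-{[(2S)-2-[(4-methoxyphenyl)methoxy]pent-4-en-1-yl]oxy}butanoate | COC(=O)[C@@H](CC)OC[C@@H](OCc1ccc(OC)cc1)CC=C | intermediate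
10 | (2R)-2-{[(2S)-2-[(4-methoxyphenyl)methoxy]pent-4-en-1-yl]oxy}butanoic acid | OC(=O)[C@@H](CC)OC[C@@H](OCc1ccc(OC)cc1)CC=C | intermediate
11 | (2R)-2-{[(2S)-2-[(4-methoxyphenyl)methoxy]pent-4-en-1-yl]oxy}butanoic ethyl carbonic anhydride | CCOC(=O)OC(=O)[C@@H](CC)OC[C@@H](OCc1ccc(OC)cc1)CC=C | intermediate (not isolated)
12 | (3R)-1-diazo-3-{[(2S)-2-[(4-methoxyphenyl)methoxy]pent-4-en-1-yl]oxy}pentan-2-one | [N-]=[N+]=CC(=O)[C@@H](CC)OC[C@@H](OCc1ccc(OC)cc1)CC=C | intermediate
13 | (2R,5R)-2-ethyl-5-[(1S)-1-[(4-methoxyphenyl)methoxy]but-3-en-1-yl]oxolan-3-one | C=CC[C@H](OCc1ccc(OC)cc1)[C@H]1CC(=O)[C@@H](CC)O1 | intermediate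
14 | (2R,3R,5R)-2-ethyl-5-[(1S)-1-[(4-methoxyphenyl)methoxy]but-3-en-1-yl]oxolan-3-ol | C=CC[C@H](OCc1ccc(OC)cc1)[C@H]1C[C@@H](O)[C@@H](CC)O1 | intermediate
15 | (2R,3S,5R)-3-bromo-2-ethyl-5-[(1S)-1-[(4-methoxyphenyl)methoxy]but-3-en-1-yl]oxolane | C=CC[C@H](OCc1ccc(OC)cc1)[C@H]1C[C@H](Br)[C@@H](CC)O1 | intermediate
16 | (4S)-4-[(2R,4S,5R)-4-bromo-5-ethyloxolan-2-yl]-4-[(4-methoxyphenyl)methoxy]butane-1,2-diol (both C2 epimers) | OCC(O)C[C@H](OCc1ccc(OC)cc1)[C@H]1C[C@H](Br)[C@@H](CC)O1 | intermediate (not isolated)
17 | (3S)-3-[(2R,4S,5R)-4-bromo-5-ethyloxolan-2-yl]-3-[(4-methoxyphenyl)methoxy]propanal | O=CC[C@H](OCc1ccc(OC)cc1)[C@H]1C[C@H](Br)[C@@H](CC)O1 | intermediate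
18 | (but-3-en-1-yl)triphenylphosphonium bromide | C=CCC[P+](c1ccccc1)(c1ccccc1)c1ccccc1.[Br-] | starting material
19 | (but-3-en-1-ylidene)triphenyl-λ5-phosphane | C=CCC=P(c1ccccc1)(c1ccccc1)c1ccccc1 | intermediate (not isolated)
20 | (2R,3S,5R)-3-bromo-2-ethyl-5-[(1S,3Z)-1-[(4-methoxyphenyl)methoxy]hepta-3,6-dien-1-yl]oxolane | C=CC/C=C\C[C@H](OCc1ccc(OC)cc1)[C@H]1C[C@H](Br)[C@@H](CC)O1 | intermediate
21 | (1S,3Z)-1-[(2R,4S,5R)-4-bromo-5-ethyloxolan-2-yl]hepta-3,6-dien-1-ol | C=CC/C=C\C[C@H](O)[C@H]1C[C@H](Br)[C@@H](CC)O1 | intermediate
22 | (1S)-1-[(2R,4S,5R)-4-bromo-5-ethyloxolan-2-yl]-2-[(2R,3S)-3-(prop-2-en-1-yl)oxiran-2-yl]ethan-1-ol | C=CC[C@@H]1O[C@@H]1C[C@H](O)[C@H]1C[C@H](Br)[C@@H](CC)O1 | intermediate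
23 | (1R)-1-[(2R,4S,5R)-4-bromo-5-ethyloxolan-2-yl]-2-[(2R,3S)-3-(prop-2-en-1-yl)oxiran-2-yl]ethyl 4-nitrobenzoate | C=CC[C@@H]1O[C@@H]1C[C@@H](OC(=O)c2ccc(cc2)[N+](=O)[O-])[C@H]1C[C@H](Br)[C@@H](CC)O1 | intermediate
24 | (1R)-1-[(2R,4S,5R)-4-bromo-5-ethyloxolan-2-yl]-2-[(2R,3S)-3-(prop-2-en-1-yl)oxiran-2-yl]ethan-1-ol | C=CC[C@@H]1O[C@@H]1C[C@@H](O)[C@H]1C[C@H](Br)[C@@H](CC)O1 | intermediate
25 | (2R,3S,5R)-3-bromo-5-[(1S)-1-bromo-2-[(2R,3S)-3-(prop-2-en-1-yl)oxiran-2-yl]ethyl]-2-ethyloxolane | C=CC[C@@H]1O[C@@H]1C[C@H](Br)[C@H]1C[C@H](Br)[C@@H](CC)O1 | intermediate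
26 | (2E)-4-[(2S,3R)-3-{(2S)-2-bromo-2-[(2R,4S,5R)-4-bromo-5-ethyloxolan-2-yl]ethyl}oxiran-2-yl]but-2-enal | O=C/C=C/C[C@@H]1O[C@@H]1C[C@H](Br)[C@H]1C[C@H](Br)[C@@H](CC)O1 | intermediate
27 | (2R,3S,5R)-3-bromo-5-[(1S)-1-bromo-2-[(2R,3S)-3-[(2E)-pent-2-en-4-yn-1-yl]oxiran-2-yl]ethyl]-2-ethyloxolane | C#C/C=C/C[C@@H]1O[C@@H]1C[C@H](Br)[C@H]1C[C@H](Br)[C@@H](CC)O1 | target

## Step count and least certain steps

Total: 20 steps. Longest linear sequence: 18 steps (steps 1 to 3 and 6 to 20, from 1). Steps 4 and 5 form the short branch from 6.

Step 9 (key step). The carbenoid may be diverted. The C9 oxygen inductively deactivates C10–H, which could leave room for 1,6 insertion at the C9 methine, carbene dimerisation or capture by traces of water, and the cis preference could be incomplete.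

Step 6. Substitution may lose to E2 elimination of the triflate, to attack of the alkoxide at the ester carbonyl, or to erosion of configuration at C13 before the alkoxide arrives. The fallback uses a carboxylate electrophile, which cannot be acylated. It sets out from 5 and returns at 10, passing over 8, 9 and step 7. The sodium alkoxide of 5 (excess NaH, THF/DMF, 50 °C) would displace bromide from the sodium salt of (2S)-2-bromobutanoic acid F1 with inversion, and acidification would give 10 directly.

Step 15. Facial selectivity may be poor if chelation of vanadium by the ring oxygen competes with the simple chair. The C9 hydroxyl may also open the new oxirane under Lewis-acid promotion. The fallback builds the oxirane by iodocarbonate cyclisation. It sets out from 21 and returns at 22.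
- Acylation (Boc2O, DMAP, MeCN) would give tert-butyl (1S,3Z)-1-[(2R,4S,5R)-4-bromo-5-ethyloxolan-2-yl]hepta-3,6-dien-1-yl carbonate F2.
- IBr in toluene at −85 °C should close the six-membered carbonate with the new C7–O bond cis to the C9 substituent and iodine anti at C6, giving (4S,6R)-4-[(2R,4S,5R)-4-bromo-5-ethyloxolan-2-yl]-6-[(1R)-1-iodobut-3-en-1-yl]-1,3-dioxan-2-one F3.
- K2CO3 in MeOH would cleave the carbonate, and the C7 alkoxide would displace iodide with inversion at C6 to give 22.

Step 18. The ring oxygen may take part in the departure of the activated C9 oxygen, leading to retention or ring expansion through an oxonium ion. Bromide in the phosphonium medium may open the oxirane, and HBr may be lost. The fallback separates activation from displacement. It sets out from 24 and returns at 25. Sulfonylation (ClCH2SO2Cl, 2,6-lutidine, CH2Cl2, 0 °C) would give (1R)-1-[(2R,4S,5R)-4-bromo-5-ethyloxolan-2-yl]-2-[(2R,3S)-3-(prop-2-en-1-yl)oxiran-2-yl]ethyl chloromethanesulfonate F4. Bu4NBr in toluene at rt to 40 °C would displace the sulfonate with inversion in the absence of any Lewis acid.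

Step 20. Deprotonation may compete with addition. Removal of a C5 proton from the enal would be followed by opening of the oxirane, and the lithium reagent may also cause E2 loss of HBr. The fallback builds the enyne by cross-coupling under weakly basic conditions. It sets out from 25 and returns at 27.
- Cross-metathesis with vinylboronic acid pinacol ester (second-generation Grubbs catalyst (H2IMes)(PCy3)Cl2Ru=CHPh, CH2Cl2, 40 °C) would give 2-[(1E)-3-[(2S,3R)-3-{(2S)-2-bromo-2-[(2R,4S,5R)-4-bromo-5-ethyloxolan-2-yl]ethyl}oxiran-2-yl]prop-1-en-1-yl]-4,4,5,5-tetramethyl-1,3,2-dioxaborolane F5.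
- Suzuki–Miyaura coupling with (bromoethynyl)trimethylsilane (Pd(PPh3)4, K3PO4, THF/H2O, rt) would give trimethyl{(3E)-5-[(2S,3R)-3-{(2S)-2-bromo-2-[(2R,4S,5R)-4-bromo-5-ethyloxolan-2-yl]ethyl}oxiran-2-yl]pent-3-en-1-yn-1-yl}silane F6.
- K2CO3 in MeOH at 0 °C would remove the silyl group to give 27.

## Further compounds

F1 | step 6 | (2S)-2-bromobutanoic acid | CC[C@H](Br)C(=O)O
F2 | step 15 | tert-butyl (1S,3Z)-1-[(2R,4S,5R)-4-bromo-5-ethyloxolan-2-yl]hepta-3,6-dien-1-yl carbonate | C=CC/C=C\C[C@H](OC(=O)OC(C)(C)C)[C@H]1C[C@H](Br)[C@@H](CC)O1
F3 | step 15 | (4S,6R)-4-[(2R,4S,5R)-4-bromo-5-ethyloxolan-2-yl]-6-[(1R)-1-iodobut-3-en-1-yl]-1,3-dioxan-2-one | C=CC[C@@H](I)[C@H]1C[C@H](OC(=O)O1)[C@H]2C[C@H](Br)[C@@H](CC)O2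
F4 | step 18 | (1R)-1-[(2R,4S,5R)-4-bromo-5-ethyloxolan-2-yl]-2-[(2R,3S)-3-(prop-2-en-1-yl)oxiran-2-yl]ethyl chloromethanesulfonate | C=CC[C@@H]1O[C@@H]1C[C@@H](OS(=O)(=O)CCl)[C@H]1C[C@H](Br)[C@@H](CC)O1
F5 | step 20 | 2-[(1E)-3-[(2S,3R)-3-{(2S)-2-bromo-2-[(2R,4S,5R)-4-bromo-5-ethyloxolan-2-yl]ethyl}oxiran-2-yl]prop-1-en-1-yl]-4,4,5,5-tetramethyl-1,3,2-dioxaborolane | CC1(C)OB(/C=C/C[C@@H]2O[C@@H]2C[C@H](Br)[C@H]2C[C@H](Br)[C@@H](CC)O2)OC1(C)C
F6 | step 20 | trimethyl{(3E)-5-[(2S,3R)-3-{(2S)-2-bromo-2-[(2R,4S,5R)-4-bromo-5-ethyloxolan-2-yl]ethyl}oxiran-2-yl]pent-3-en-1-yn-1-yl}silane | C[Si](C)(C)C#C/C=C/C[C@@H]1O[C@@H]1C[C@H](Br)[C@H]1C[C@H](Br)[C@@H](CC)O1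
A1 | alternative 1 | (1S)-1-[(2R,4S,5R)-4-bromo-5-ethyloxolan-2-yl]-2-[(2R,3S)-3-(prop-2-en-1-yl)oxiran-2-yl]ethan-1-ol | C=CC[C@@H]1O[C@@H]1C[C@H](O)[C@H]1C[C@H](Br)[C@@H](CC)O1
A2 | alternative 2 | 1-[(1R,2R)-2-{(1R,3S)-3-bromo-3-[(2R,4S,5R)-4-bromo-5-ethyloxolan-2-yl]-1-[(tert-butyldimethylsilyl)oxy]propyl}cyclopropyl]-3-(trimethylsilyl)prop-2-yn-1-ol (either configuration at the carbinol carbon) | C[Si](C)(C)C#CC(O)[C@@H]1C[C@H]1[C@H](O[Si](C)(C)C(C)(C)C)C[C@H](Br)[C@H]2C[C@H](Br)[C@@H](CC)O2
A3 | alternative 2 | {(3E,6R,7R,9S)-6,9-dibromo-9-[(2R,4S,5R)-4-bromo-5-ethyloxolan-2-yl]-7-[(tert-butyldimethylsilyl)oxy]non-3-en-1-yn-1-yl}trimethylsilane | C[Si](C)(C)C#C/C=C/C[C@@H](Br)[C@H](O[Si](C)(C)C(C)(C)C)C[C@H](Br)[C@H]1C[C@H](Br)[C@@H](CC)O1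
A4 | alternative 3 | furan | c1ccoc1
A5 | alternative 3 | 2-bromoprop-2-enal (2-bromoacrolein) | C=C(Br)C=O
A6 | alternative 3 | 2-endo-bromo-7-oxabicyclo[2.2.1]hept-5-ene-2-exo-carbaldehyde (enantiomer shown) | C1=C[C@H]2O[C@@H]1C[C@]2(Br)C=O
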